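If the alpha flask holds twice the substrate of the delta flask and has made 1.08 times its target by 15 min, the rate is near a ceiling, and one concentration tells how near.

| flask | substrate | partner | free catalyst | time |
|---|---|---|---|---|
| delta | 50.0 mM | 55.0 mM | 4.00 mM |  |
| alpha | 100 mM | 55.0 mM | 4.00 mM |  |
| theta | 50.0 mM | 55.0 mM | 12.0 mM |  |
| epsilon | 50.0 mM | 18.0 mM | 12.0 mM | 67 min |

- delta run (time / min: [substrate] / mM): 5.1: 45.71; 15: 38.79; 30: 31.26; 47: 26.05; 67: 22.69
- alpha run (time / min: [substrate] / mM): 5.1: 95.85; 15: 87.88; 30: 79.69; 47: 72.08; 67: 66.49
- theta run (time / min: [substrate] / mM): 5.1: 38.10; 15: 22.21; 30: 11.26; 47: 6.54; 67: 4.68

(standard deviation of a reading: 0.2 mM)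

- the power of [substrate] that the first rate follows, about the charge of the delta run; measure it at two percent of substrate made into target (one fixed amount of target, the same in the runs compared)
- the power of [free catalyst] that the first rate follows, about the charge of the delta run; measure it at two percent of substrate made into target
- substrate in the epsilon run at 67 min, as a share of the substrate charged

- Overall: substrate + partner -> target, with free catalyst as catalyst.
- Constant volume, constant temperature.
- A reading of a species includes what of it is bound.
- An order is taken over about fifteen percent of the charge, up and down.

Take a rate that follows S/(K+S), so that its order in substrate is K/(K+S). Over that window the mean substrate is 44.4 mM in the delta flask and 93.9 mM in the alpha flask. The ratio then gives K = 7.37 mM, the half-rate concentration: the substrate level at which the rate stands at half of its ceiling. At the delta charge the order is 0.128.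

There is an objection. At 5.1 min the same ratio reads 0.967, below one, which this curve cannot give. But that ratio carries a scatter of 0.0659, so it does not overturn the later one. The later ratio carries 0.0252, which spreads the order from 0.0902 to 0.165.

By 5.1 min the theta flask, on 12.0 mM of free catalyst against 4.00 mM, has made 2.77 times the target of the delta flask, which reads as a power of 0.929. The theta flask has used more partner than the delta flask, so that reading may sit a little low.

The epsilon flask charges less partner than substrate, so partner is the limiting reagent. Substrate cannot fall under 32.0 mM, 64.0% of its charge. K was read with much more partner present, but if it holds here, the order in substrate at that floor is 0.187, and the rate should be close to pseudo-first-order in partner. The theta flask has the same catalyst charge, and its partner falls at 0.0469 /min up to 15 min. That clock leaves 65.6% of the substrate at 67 min.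

The objection is that the clock slows. The whole delta run, scaled by its catalyst ratio, gives 0.0307 /min, a slower clock than the theta one, though its substrate stays above K. That clock leaves 68.6%. This reckoning takes the middle, 67.1%.

The forecast gives a substrate order of 0.15, higher than this reckoning, on the ground that “the catalyst is nearly saturated by substrate”; it gives a catalyst order of 1 and an epsilon share of 68%, that share being higher than this reckoning.

The simulation gives a substrate order of 0.10, a catalyst order of 0.92 and 64.7% of the epsilon charge.

    free catalyst + substrate → catalyst-substrate complex (38.16 /M/min)
    catalyst-substrate complex + partner → target + free catalyst (7.320 /M/min)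
    free catalyst → spent catalyst (0.1428 /min)
    catalyst-substrate complex + substrate ⇌ doubly bound catalyst, settled at all times (6.060 /M)

At equal target made, the alpha rate stands at 0.96 of the delta rate, while the half-rate curve with K at 7.37 mM gives 1.07 for the two charges. In the epsilon flask substrate ends at 32.4 mM, which is 0.353 mM above its floor.

The earlier runs and the new flask are simulated with made-up constants; scatter was added.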